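A direct plan would spend six steps on phloroglucinol (statistical diacetylation, Mitsunobu prenylation, Claisen shift with re-acetylation, aminolysis of one acetate, iodination, silylation) to reach aryl iodide A1, and couple it with vinylstannane A2 (Stille).
Sharpless epoxidation and oxidation would give epoxy aldehyde A3; phenoxide opening of the epoxide would close a five-membered ring (A4), and a silyl-triggered acyloin shift would enlarge it to chromanone triacetate A5, which acid methanolysis would unmask.
Weakest would be the ring enlargement A4 → A5: it has no precedent on this ring system, aryl migration competes, C3 rests on a rotamer preference, and it falls on the most precious material.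
Next would be the closure A3 → A4: C2 would be set by SN2 attack at a benzylic carbon that ionises easily, in the strained 5-endo mode, under base beside three aryl acetates that can migrate.
Third would be the run-up to A1: six steps for one C–C bond, the rest acetyl and silyl bookkeeping that leans on a statistical acetylation and an untested selective aminolysis.

Plan of the new route
Retrosynthesis: the C3–O bond is cut first, then the C2–C1' bond, so that ring B leaves as an arylboronic acid and a flat 6-(1,1-dimethylallyl)chromone remains. Next come the C6–C1'' bond (Claisen shift from O5) and the O1–C2 and C2–C3 bonds of ring C (formamide acetal on an acetophenone).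
Forward order of rings: ring A is bought, ring C is closed as a chromone (step 2), ring B is attached last (step 5). C2 and C3 become stereocentres only then, C2 by the catalyst and C3 by C2.
Feature that allows this: C2 is the β-carbon of the C4 carbonyl and carries ring B by a single bond, so the C2=C3 bond of a chromone can accept the aryl group. C4a blocks one ortho position of O5, so a prenyl group on O5 can rearrange to C6 only.
No epoxide, no five-membered ring and no ring enlargement occur, and no nucleophile ever displaces a group at C2. The ring-A oxygens are told apart by their own reactivity, at the cost of one silylation.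

Key step: step 5

Remark: the sense of induction in step 5 is assigned by analogy. (S)-Biaryl bisphosphine–rhodium catalysts arylate cyclic enones to (S)-3-aryl ketones, and the chromone maps onto the enone with O1 in place of the γ-carbon. Should the parent chromone show the other sense, the (R)-ligand is used. MeO-F12-BIPHEP is 6,6'-dimethoxy-2,2'-bis[bis(3,4,5-trifluorophenyl)phosphino]-1,1'-biphenyl.

Step 1
Reactants: 1 1-(2,4,6-trihydroxyphenyl)ethan-1-one (phloroacetophenone)
Product: 2 1-{2,6-dihydroxy-4-[(triisopropylsilyl)oxy]phenyl}ethan-1-one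
Conditions: TIPSCl (1.05 equiv), imidazole (2.2 equiv), DMF, 0 °C → rt
Reagents that add atoms: triisopropylsilyl chloride, CC(C)[Si](Cl)(C(C)C)C(C)C
Why: Chemoselective O-silylation: the 4-hydroxyl is para to the acetyl group, the most acidic and the only one not flanked by it, so one equivalent of the bulky chlorosilane should silylate it alone and leave the two equivalent ortho hydroxyls free.

Step 2
Reactants: 2 1-{2,6-dihydroxy-4-[(triisopropylsilyl)oxy]phenyl}ethan-1-one
Product: 4 5-hydroxy-7-[(triisopropylsilyl)oxy]-4H-chromen-4-one, via enaminone 3 (not isolated)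
Conditions: Me2NCH(OMe)2 (1.5 equiv), toluene, 80 °C; then 1 M aq. HCl, CH2Cl2, 0 °C → rt
Reagents that add atoms: N,N-dimethylformamide dimethyl acetal, COC(OC)N(C)C
Why: Chromone synthesis by enaminone formation and cyclisation: the acetal condenses at the acetyl methyl group, and on acidification either of the two equivalent ortho hydroxyls (mirror plane of 2) adds to the enaminone with loss of dimethylamine, so ring C closes without a regiochemical choice and the other hydroxyl becomes the chelated 5-OH.

Step 3
Reactants: 4 5-hydroxy-7-[(triisopropylsilyl)oxy]-4H-chromen-4-one; 5 3-methylbut-2-en-1-ol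
Product: 6 5-[(3-methylbut-2-en-1-yl)oxy]-7-[(triisopropylsilyl)oxy]-4H-chromen-4-one
Conditions: PPh3, DIAD, THF, 0 °C → rt
Reagents that add atoms: none
Why: Mitsunobu etherification joins the only free phenol, O5, to the primary allylic carbon without allyl transposition, under neutral conditions that spare the aryl silyl ether and avoid C-alkylation.

Step 4
Reactants: 6 5-[(3-methylbut-2-en-1-yl)oxy]-7-[(triisopropylsilyl)oxy]-4H-chromen-4-one
Product: 8 5-[(tert-butyldimethylsilyl)oxy]-6-(2-methylbut-3-en-2-yl)-7-[(triisopropylsilyl)oxy]-4H-chromen-4-one, via phenol 7 (not isolated)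
Conditions: PhNEt2, 195 °C, sealed tube; then TBSOTf (1.5 equiv), 0 °C → rt
Reagents that add atoms: tert-butyldimethylsilyl trifluoromethanesulfonate, CC(C)(C)[Si](C)(C)OS(=O)(=O)C(F)(F)F
Why: Aromatic Claisen rearrangement ([3,3]-sigmatropic, allyl inversion to the 1,1-dimethylallyl group): of the two ortho positions of O5 the ring-fusion carbon C4a is blocked, so the group can arrive at C6 only, on a flat achiral substrate that has no stereocentre to lose, the amine solvent should speed tautomerisation of the dienone to phenol 7 before a Cope shift to C8 intervenes, and silylation in the same flask masks the chelating 5-OH for step 5.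

Step 5
Reactants: 8 5-[(tert-butyldimethylsilyl)oxy]-6-(2-methylbut-3-en-2-yl)-7-[(triisopropylsilyl)oxy]-4H-chromen-4-one; 9 {4-[(tert-butyldimethylsilyl)oxy]phenyl}boronic acid
Product: 10 (2S)-5-[(tert-butyldimethylsilyl)oxy]-2-{4-[(tert-butyldimethylsilyl)oxy]phenyl}-6-(2-methylbut-3-en-2-yl)-7-[(triisopropylsilyl)oxy]chroman-4-one
Conditions: [Rh(OH)((S)-MeO-F12-BIPHEP)]2 (3 mol % Rh, preformed from [Rh(OH)(cod)]2 and the ligand), 9 (3 equiv), CH2Cl2/H2O (10:1), rt
Reagents that add atoms: none
Why: Hayashi–Miyaura reaction (rhodium-catalysed asymmetric 1,4-addition of an arylboronic acid), for which the enantioselective arylation of chromones to flavanones is the closest known case: transmetalation gives an aryl–rhodium species, the C2=C3 bond inserts to form C2–C1' and an oxa-π-allyl rhodium enolate, and water protonates C3 and returns the Rh–OH catalyst. No ring is closed here, ring B is joined to the preformed A/C bicycle. The only new stereocentre, C2, is set by the chiral bisphosphine, which leaves one face of the flat chromone open to the migrating aryl group (2S expected from the S ligand). The step needs 1,4- rather than 1,2-addition, which is inherent in the insertion mechanism, and it must leave the vinyl group alone, which as an unactivated alkene next to a quaternary carbon does not insert into aryl–rhodium bonds. It also needs the flavanone to survive without retro-oxa-Michael opening of ring C, which the base-free two-phase medium at room temperature and the silylated O5 (no acidic, chelating phenol) should secure. The electron-poor ligand is chosen because it keeps the catalyst fast enough at this temperature.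

Step 6
Reactants: 10 (2S)-5-[(tert-butyldimethylsilyl)oxy]-2-{4-[(tert-butyldimethylsilyl)oxy]phenyl}-6-(2-methylbut-3-en-2-yl)-7-[(triisopropylsilyl)oxy]chroman-4-one
Product: 13 (2R,3R)-5-[(tert-butyldimethylsilyl)oxy]-2-{4-[(tert-butyldimethylsilyl)oxy]phenyl}-3-hydroxy-6-(2-methylbut-3-en-2-yl)-7-[(triisopropylsilyl)oxy]chroman-4-one, via enol silane 11 (not isolated), via siloxy ketone 12 (not isolated)
Conditions: TMSOTf (1.5 equiv), Et3N (3 equiv), CH2Cl2, 0 °C; pentane filtration; DMDO (1.1 equiv, acetone), −78 → −40 °C; aq. citric acid, THF, 0 °C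
Reagents that add atoms: dimethyldioxirane, CC1(C)OO1
Why: Rubottom oxidation: soft enolisation gives enol silane 11 without a free enolate (so no β-elimination of O1), the dioxirane should epoxidise the electron-rich C3=C4 bond on the face anti to the C2 aryl group far faster than it attacks the monosubstituted vinyl group, and silyl migration to 12 followed by hydrolysis leaves the 3-hydroxyl trans to the aryl group, that is (2R,3R), the C2 descriptor changing only because C3 now outranks the aryl carbon.

Step 7
Reactants: 13 (2R,3R)-5-[(tert-butyldimethylsilyl)oxy]-2-{4-[(tert-butyldimethylsilyl)oxy]phenyl}-3-hydroxy-6-(2-methylbut-3-en-2-yl)-7-[(triisopropylsilyl)oxy]chroman-4-one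
Product: 14 (2R,3R)-3,5,7-trihydroxy-2-(4-hydroxyphenyl)-6-(2-methylbut-3-en-2-yl)chroman-4-one
Conditions: TBAF (4 equiv), AcOH (4 equiv), THF, 0 °C → rt
Reagents that add atoms: none
Why: Fluoride-mediated cleavage of the three aryl silyl ethers, buffered with acetic acid so that no phenoxide builds up that could open ring C through a quinone methide and epimerise C2, and free of strong acid that could add the flanking hydroxyls to the vinyl group.

Compound list
1 | 1-(2,4,6-trihydroxyphenyl)ethan-1-one | CC(=O)c1c(O)cc(O)cc1O | starting material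
2 | 1-{2,6-dihydroxy-4-[(triisopropylsilyl)oxy]phenyl}ethan-1-one | CC(=O)c1c(O)cc(O[Si](C(C)C)(C(C)C)C(C)C)cc1O | intermediate
3 | (E)-1-{2,6-dihydroxy-4-[(triisopropylsilyl)oxy]phenyl}-3-(dimethylamino)prop-2-en-1-one | CN(C)/C=C/C(=O)c1c(O)cc(O[Si](C(C)C)(C(C)C)C(C)C)cc1O | intermediate
4 | 5-hydroxy-7-[(triisopropylsilyl)oxy]-4H-chromen-4-one | O=c1ccoc2cc(O[Si](C(C)C)(C(C)C)C(C)C)cc(O)c12 | intermediate
5 | 3-methylbut-2-en-1-ol | CC(C)=CCO | starting material
6 | 5-[(3-methylbut-2-en-1-yl)oxy]-7-[(triisopropylsilyl)oxy]-4H-chromen-4-one | CC(C)=CCOc1cc(O[Si](C(C)C)(C(C)C)C(C)C)cc2occc(=O)c12 | intermediate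
7 | 5-hydroxy-6-(2-methylbut-3-en-2-yl)-7-[(triisopropylsilyl)oxy]-4H-chromen-4-one | C=CC(C)(C)c1c(O[Si](C(C)C)(C(C)C)C(C)C)cc2occc(=O)c2c1O | intermediate
8 | 5-[(tert-butyldimethylsilyl)oxy]-6-(2-methylbut-3-en-2-yl)-7-[(triisopropylsilyl)oxy]-4H-chromen-4-one | C=CC(C)(C)c1c(O[Si](C(C)C)(C(C)C)C(C)C)cc2occc(=O)c2c1O[Si](C)(C)C(C)(C)C | intermediate
9 | {4-[(tert-butyldimethylsilyl)oxy]phenyl}boronic acid | CC(C)(C)[Si](C)(C)Oc1ccc(B(O)O)cc1 | starting material
10 | (2S)-5-[(tert-butyldimethylsilyl)oxy]-2-{4-[(tert-butyldimethylsilyl)oxy]phenyl}-6-(2-methylbut-3-en-2-yl)-7-[(triisopropylsilyl)oxy]chroman-4-one | C=CC(C)(C)c1c(O[Si](C(C)C)(C(C)C)C(C)C)cc2c(c1O[Si](C)(C)C(C)(C)C)C(=O)C[C@@H](c1ccc(O[Si](C)(C)C(C)(C)C)cc1)O2 | intermediate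
11 | (2S)-5-[(tert-butyldimethylsilyl)oxy]-2-{4-[(tert-butyldimethylsilyl)oxy]phenyl}-6-(2-methylbut-3-en-2-yl)-7-[(triisopropylsilyl)oxy]-4-[(trimethylsilyl)oxy]-2H-chromene | C=CC(C)(C)c1c(O[Si](C(C)C)(C(C)C)C(C)C)cc2c(c1O[Si](C)(C)C(C)(C)C)C(O[Si](C)(C)C)=C[C@@H](c1ccc(O[Si](C)(C)C(C)(C)C)cc1)O2 | intermediate
12 | (2R,3R)-5-[(tert-butyldimethylsilyl)oxy]-2-{4-[(tert-butyldimethylsilyl)oxy]phenyl}-6-(2-methylbut-3-en-2-yl)-7-[(triisopropylsilyl)oxy]-3-[(trimethylsilyl)oxy]chroman-4-one | C=CC(C)(C)c1c(O[Si](C(C)C)(C(C)C)C(C)C)cc2c(c1O[Si](C)(C)C(C)(C)C)C(=O)[C@H](O[Si](C)(C)C)[C@@H](c1ccc(O[Si](C)(C)C(C)(C)C)cc1)O2 | intermediate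
13 | (2R,3R)-5-[(tert-butyldimethylsilyl)oxy]-2-{4-[(tert-butyldimethylsilyl)oxy]phenyl}-3-hydroxy-6-(2-methylbut-3-en-2-yl)-7-[(triisopropylsilyl)oxy]chroman-4-one | C=CC(C)(C)c1c(O[Si](C(C)C)(C(C)C)C(C)C)cc2c(c1O[Si](C)(C)C(C)(C)C)C(=O)[C@H](O)[C@@H](c1ccc(O[Si](C)(C)C(C)(C)C)cc1)O2 | intermediate
14 | (2R,3R)-3,5,7-trihydroxy-2-(4-hydroxyphenyl)-6-(2-methylbut-3-en-2-yl)chroman-4-one | C=CC(C)(C)c1c(O)cc2c(c1O)C(=O)[C@H](O)[C@@H](c1ccc(O)cc1)O2 | target

Total step count: 7. Longest linear sequence: 7 steps (1 → 14).

Steps most likely to fail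

For step 5, the catalyst may discriminate the two faces of the chromone poorly, or turn over so slowly that ring C opens and the resulting chalcone is arylated a second time. The fallback replaces asymmetric induction by resolution. It sets out from 8: the same addition of 9 with [Rh(OH)(cod)]2 alone (dioxane/H2O, 40 °C) would give the racemic flavanone rac-5-[(tert-butyldimethylsilyl)oxy]-2-{4-[(tert-butyldimethylsilyl)oxy]phenyl}-6-(2-methylbut-3-en-2-yl)-7-[(triisopropylsilyl)oxy]chroman-4-one F1. Kinetic resolution by asymmetric transfer hydrogenation (RuCl(p-cymene)(TsDPEN), the antipode that reduces the 2R ketone, HCO2H/Et3N, rt, stopped near half conversion) leaves the vinyl group untouched. It would convert the unwanted enantiomer into the cis alcohol (2R,4R)-5-[(tert-butyldimethylsilyl)oxy]-2-{4-[(tert-butyldimethylsilyl)oxy]phenyl}-6-(2-methylbut-3-en-2-yl)-7-[(triisopropylsilyl)oxy]chroman-4-ol F2 and leave the 2S ketone. The route is rejoined at 10.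

For step 4, the dienone formed by the [3,3] shift may undergo a second, Cope shift to C8 before it tautomerises, or the new phenol may add to the vinyl group at this temperature. The fallback makes the C6–C1'' bond by cross-coupling instead of rearrangement. It sets out from 4: iodination with benzyltrimethylammonium dichloroiodate and CaCO3 (CH2Cl2/MeOH, rt), which the free 5-OH should direct to C6, would give 5-hydroxy-6-iodo-7-[(triisopropylsilyl)oxy]-4H-chromen-4-one F3. Suzuki–Miyaura coupling with commercial 3-methylbut-2-en-1-ylboronic acid pinacol ester would follow, under a palladium catalyst whose biaryl phosphine ligand steers the allyl group to γ-attack (Pd(OAc)2, K3PO4, THF/H2O, 40–60 °C). It should give phenol 7, where the route is rejoined (silylation as in the second half of step 4).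

For step 6, enolisation of the hindered C4 carbonyl (peri to the 5-silyloxy group) may stay incomplete, or ring C may open by β-elimination of O1 while the enol silane is made. The fallback traps the enolate of the conjugate addition itself, so that ketone 10 is never made. It sets out from 8: the Grignard reagent {4-[(tert-butyldimethylsilyl)oxy]phenyl}magnesium bromide F4 (from commercial (4-bromophenoxy)(tert-butyl)dimethylsilane and Mg, THF) would be converted with ZnCl2 into {4-[(tert-butyldimethylsilyl)oxy]phenyl}zinc chloride F5. This would be added to the chromone with [RhCl((S)-binap)]2 in the presence of Me3SiCl (THF, rt). The rhodium enolate is silylated as it forms, which should give enol silane 11 directly. The route is rejoined at 11.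

Further compounds
F1 | step 5 | rac-5-[(tert-butyldimethylsilyl)oxy]-2-{4-[(tert-butyldimethylsilyl)oxy]phenyl}-6-(2-methylbut-3-en-2-yl)-7-[(triisopropylsilyl)oxy]chroman-4-one | C=CC(C)(C)c1c(O[Si](C(C)C)(C(C)C)C(C)C)cc2c(c1O[Si](C)(C)C(C)(C)C)C(=O)CC(c1ccc(O[Si](C)(C)C(C)(C)C)cc1)O2
F2 | step 5 | (2R,4R)-5-[(tert-butyldimethylsilyl)oxy]-2-{4-[(tert-butyldimethylsilyl)oxy]phenyl}-6-(2-methylbut-3-en-2-yl)-7-[(triisopropylsilyl)oxy]chroman-4-ol | C=CC(C)(C)c1c(O[Si](C(C)C)(C(C)C)C(C)C)cc2c(c1O[Si](C)(C)C(C)(C)C)[C@H](O)C[C@H](c1ccc(O[Si](C)(C)C(C)(C)C)cc1)O2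
F3 | step 4 | 5-hydroxy-6-iodo-7-[(triisopropylsilyl)oxy]-4H-chromen-4-one | O=c1ccoc2cc(O[Si](C(C)C)(C(C)C)C(C)C)c(I)c(O)c12
F4 | step 6 | {4-[(tert-butyldimethylsilyl)oxy]phenyl}magnesium bromide | CC(C)(C)[Si](C)(C)Oc1ccc([Mg]Br)cc1
F5 | step 6 | {4-[(tert-butyldimethylsilyl)oxy]phenyl}zinc chloride | CC(C)(C)[Si](C)(C)Oc1ccc([Zn]Cl)cc1
A1 | direct plan | 5-[(tert-butyldimethylsilyl)oxy]-4-iodo-2-(2-methylbut-3-en-2-yl)-1,3-phenylene diacetate | C=CC(C)(C)c1c(OC(C)=O)cc(O[Si](C)(C)C(C)(C)C)c(I)c1OC(C)=O
A2 | direct plan | 4-[(Z)-3-hydroxy-2-(tributylstannyl)prop-1-en-1-yl]phenyl acetate | OC/C(=C/c1ccc(OC(C)=O)cc1)[Sn](CCCC)(CCCC)CCCC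
A3 | direct plan | 4-[(2R,3S)-3-(4-acetoxyphenyl)-2-formyloxiran-2-yl]-5-[(tert-butyldimethylsilyl)oxy]-2-(2-methylbut-3-en-2-yl)-1,3-phenylene diacetate | O=C[C@]1(c2c(O[Si](C)(C)C(C)(C)C)cc(OC(C)=O)c(C(C)(C)C=C)c2OC(C)=O)O[C@H]1c1ccc(OC(C)=O)cc1
A4 | direct plan | (2R,3R)-2-(4-acetoxyphenyl)-3-formyl-3-hydroxy-5-(2-methylbut-3-en-2-yl)-2,3-dihydrobenzofuran-4,6-diyl diacetate | O=C[C@@]1(O)c2c(OC(C)=O)c(C(C)(C)C=C)c(OC(C)=O)cc2O[C@@H]1c1ccc(OC(C)=O)cc1
A5 | direct plan | (2R,3R)-2-(4-acetoxyphenyl)-3-hydroxy-6-(2-methylbut-3-en-2-yl)-4-oxochromane-5,7-diyl diacetate | C=CC(C)(C)c1c(OC(C)=O)cc2c(c1OC(C)=O)C(=O)[C@H](O)[C@@H](c1ccc(OC(C)=O)cc1)O2
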